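The decalin is opened retrosynthetically at the C5–C10 bond shared by ring A (C1–C5, C10) and ring B (C5–C10), which leads back to a ten-membered (E,E)-germacra-1(10),4-diene. The key step, a proton-induced transannular cyclization terminated by water, exploits the trans C5–C10 fusion flanked by the tertiary C4 carbinol whose methyl is syn to the C10 methyl: it forms C5–C10 and C4–O and sets C4, C5 and C10 in one operation. Its precursor is the (3S)-3-silyloxy derivative of germacrone, in which the C8 carbonyl and the C7=C11 double bond are in place from the outset; C3 steers the folding. Angeloylation and a singlet-oxygen ene reaction (C11–OOH, C6=C7) complete the target.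

Key step: step 4

Assumption: eudesmane numbering is used for every compound, the ten-membered ones included, and the target is taken as the open hydroperoxy enone of the given SMILES, not a cyclic peroxyhemiketal tautomer.

Step 1
Reactants: 1 germacrone
Product: 4 rac-3-hydroxygermacrone, via allylseleninic acid 2 (not isolated), via hydroxyselanyl ether 3 (not isolated)
Conditions: SeO2 (0.3 equiv), t-BuOOH (2 equiv), CH2Cl2, 0 °C to rt; chromatography
Reagents that add atoms: selenium dioxide, O=[Se]=O (oxygen donor in the rearrangement); tert-butyl hydroperoxide, CC(C)(C)OO (stoichiometric oxidant that restores SeO2)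
Why: Riley allylic hydroxylation in the Sharpless catalytic version: the ene reaction of SeO2 should engage the most electron-rich alkene C4=C5 (C1=C10 is β,γ to the ketone, C7=C11 is an enone), place selenium on C5 and take hydrogen from the CH2 on the E side of the disubstituted terminus (C3, ranked above the C15 methyl by the Guillemonat order), after which the [2,3]-sigmatropic shift of allylseleninic acid 2 returns the E C4=C5 bond with oxygen on C3 as in 3, whose hydrolysis releases 4; C3 forms without control, so the alcohol is racemic.

Step 2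
Reactants: 4 rac-3-hydroxygermacrone
Product: 5 (S)-3-hydroxygermacrone
Conditions: immobilised Burkholderia cepacia lipase (Amano PS-IM), vinyl acetate, MTBE, 30 °C, taken just past half conversion; chromatographic removal of the (R)-acetate
Reagents that add atoms: none
Why: Lipase-catalysed kinetic resolution by irreversible transesterification: by Kazlauskas' rule the enzyme should acetylate the (R)-alcohol, whose large alkenyl carbon C4 and medium C2 methylene fit its pockets, so the slow (S)-enantiomer is recovered; no stereocentre is formed, C3 is resolved.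

Step 3
Reactants: 5 (S)-3-hydroxygermacrone; 6 tert-butyl(chloro)diphenylsilane
Product: 7 (3S)-3-(tert-butyldiphenylsilyloxy)germacrone
Conditions: 6, imidazole, DMAP (cat.), DMF, rt
Reagents that add atoms: tert-butyl(chloro)diphenylsilane (6), CC(C)(C)[Si](Cl)(c1ccccc1)c1ccccc1
Why: Imidazole-mediated silylation of a secondary alcohol, with retention at C3 because only the O–H bond reacts; the tert-butyldiphenylsilyl group is chosen because it withstands the aqueous acid of step 4, cannot bridge to C4 as an acyl group would, and is large enough to bias the fold of the ring.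

Step 4
Reactants: 7 (3S)-3-(tert-butyldiphenylsilyloxy)germacrone
Product: 9 (3S,4S,5R,10R)-3-(tert-butyldiphenylsilyloxy)-4-hydroxyeudesm-7(11)-en-8-one, via eudesm-4-yl cation 8 (not isolated)
Conditions: TsOH·H2O (0.2 equiv), acetone/H2O 4:1, 0 °C to rt
Reagents that add atoms: water, O
Why: The acid protonates C1 of the C1=C10 alkene (Markovnikov) while the C4=C5 π bond, held across the ring, attacks C10 through C5, and the resulting tertiary C4 cation 8 is quenched by water; this is the acid-promoted transannular cation–olefin cyclization of (E,E)-germacra-1(10),4-dienes to eudesman-4-ols, known for germacrone itself. Ring A (C1–C5, C10) closes 6-endo because both C4 and C5 of the attacking alkene end inside it, whereas ring B (C5–C10) closes 6-exo because C4 stays outside it. C5 and C10 are set by the crossed chair–chair conformer, in which the two E alkenes face each other with both methyls on one side, so H5 and the C10 methyl end on opposite faces (trans fusion); C4 is set by anti addition, water entering equatorially opposite the new C5–C10 bond, which leaves the C4 methyl axial on the face of the C10 methyl. The absolute sense comes from C3: of the two mirror-image folds the one that keeps the large OTBDPS group pseudo-equatorial should be preferred, because in the other the C3–O bond would be 1,3-diaxial to H1 and H5 and would replace the C3–H bond that stabilises the developing C4 cation by hyperconjugation, so (3S) is relayed to (4S,5R,10R). The step needs site selectivity for C1=C10, expected because C4=C5 is deactivated toward protonation by the allylic oxygen and C7=C11 by the carbonyl, and it needs hydration to outrun elimination, which the water-rich medium and a silyl ether unable to bridge to C4 are meant to secure.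

Step 5
Reactants: 9 (3S,4S,5R,10R)-3-(tert-butyldiphenylsilyloxy)-4-hydroxyeudesm-7(11)-en-8-one
Product: 10 (3S,4S,5R,10R)-3,4-dihydroxyeudesm-7(11)-en-8-one (3β,4α-diol)
Conditions: TBAF, AcOH, THF, 0 °C to rt
Reagents that add atoms: none
Why: Fluoride-induced cleavage of the Si–O bond, driven by the strong Si–F bond and buffered with acetic acid so that the enone and the tertiary carbinol see no free alkoxide or hydroxide; no stereocentre is touched.

Step 6
Reactants: 10 (3S,4S,5R,10R)-3,4-dihydroxyeudesm-7(11)-en-8-one; 11 angelic acid
Product: 13 3β-angeloyloxy-4α-hydroxyeudesm-7(11)-en-8-one, via angeloyl mixed anhydride 12 (not isolated)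
Conditions: 11, 2,4,6-Cl3C6H2COCl, Et3N, toluene, rt; then 10, toluene, 80 °C (no DMAP)
Reagents that add atoms: angelic acid (11), C/C=C(/C)C(=O)O
Why: Yamaguchi-type esterification through mixed anhydride 12: the secondary equatorial C3 hydroxyl attacks the unhindered angeloyl carbonyl while the flanked 2,4,6-trichlorobenzoyl carbonyl and the tertiary C4 hydroxyl stay out, and running it hot in toluene without DMAP avoids the addition–elimination that isomerises angelates to tiglates, so the Z geometry and the C3 configuration are retained.

Step 7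
Reactants: 13 3β-angeloyloxy-4α-hydroxyeudesm-7(11)-en-8-one
Product: 14 (3S,4S,5R,10R)-3-angeloyloxy-4-hydroxy-11-hydroperoxyeudesm-6-en-8-one (target)
Conditions: O2, tetraphenylporphyrin (cat.), visible light, CH2Cl2, 0 °C, stopped when 13 is consumed
Reagents that add atoms: dioxygen (as singlet oxygen), O=O
Why: Schenck ene reaction of an s-cis α,β-unsaturated ketone: singlet oxygen bonds to the β-carbon C11 and removes the axial hydrogen of C6, the alkyl group geminal to the carbonyl on C7 (gem effect), which moves the alkene to C6=C7 and leaves the tertiary hydroperoxide on the achiral C11, while the tetrasubstituted enone is expected to react ahead of the trisubstituted angelate and C5 is not touched.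

Compound list
1 | germacrone, (1(10)E,4E)-germacra-1(10),4,7(11)-trien-8-one | C1C/C=C(\C)CC(=O)C(=C(C)C)C/C=C1\C | starting material
2 | 8-oxogermacra-1(10),3,7(11)-trien-5-ylseleninic acid (racemic ene adduct, C3=C4 geometry open) | O[Se](=O)C1CC(=C(C)C)C(=O)C/C(C)=C/CC=C1C | intermediate (not isolated)
3 | 3-(hydroxyselanyloxy)germacrone (racemic) | O[Se]OC1C/C=C(\C)CC(=O)C(=C(C)C)C/C=C1\C | intermediate (not isolated)
4 | rac-3-hydroxygermacrone, (1(10)E,4E)-3-hydroxygermacra-1(10),4,7(11)-trien-8-one | OC1C/C=C(\C)CC(=O)C(=C(C)C)C/C=C1\C | intermediate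
5 | (S)-3-hydroxygermacrone | O[C@H]1C/C=C(\C)CC(=O)C(=C(C)C)C/C=C1\C | intermediate
6 | tert-butyl(chloro)diphenylsilane | CC(C)(C)[Si](Cl)(c1ccccc1)c1ccccc1 | starting material
7 | (3S)-3-(tert-butyldiphenylsilyloxy)germacrone (E,E) | CC(C)(C)[Si](c1ccccc1)(c1ccccc1)O[C@H]1C/C=C(\C)CC(=O)C(=C(C)C)C/C=C1\C | intermediate
8 | 3β-(tert-butyldiphenylsilyloxy)-8-oxoeudesm-7(11)-en-4-ylium (5α-H, 10β-methyl) | CC(C)(C)[Si](c1ccccc1)(c1ccccc1)O[C@H]1CC[C@]2(C)CC(=O)C(=C(C)C)C[C@H]2[C+]1C | intermediate (not isolated)
9 | (3S,4S,5R,10R)-3-(tert-butyldiphenylsilyloxy)-4-hydroxyeudesm-7(11)-en-8-one (3β-OSi, 4α-OH, 5α-H, 10β-methyl) | CC(C)(C)[Si](c1ccccc1)(c1ccccc1)O[C@H]1CC[C@]2(C)CC(=O)C(=C(C)C)C[C@H]2[C@]1(C)O | intermediate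
10 | (3S,4S,5R,10R)-3,4-dihydroxyeudesm-7(11)-en-8-one (3β,4α-diol) | O[C@H]1CC[C@]2(C)CC(=O)C(=C(C)C)C[C@H]2[C@]1(C)O | intermediate
11 | angelic acid, (Z)-2-methylbut-2-enoic acid | C/C=C(/C)C(=O)O | starting material
12 | angelic 2,4,6-trichlorobenzoic anhydride | C/C=C(/C)C(=O)OC(=O)c1c(Cl)cc(Cl)cc1Cl | intermediate (not isolated)
13 | 3β-angeloyloxy-4α-hydroxyeudesm-7(11)-en-8-one (3S,4S,5R,10R) | C/C=C(/C)C(=O)O[C@H]1CC[C@]2(C)CC(=O)C(=C(C)C)C[C@H]2[C@]1(C)O | intermediate
14 | 3β-angeloyloxy-4α-hydroxy-11-hydroperoxyeudesm-6-en-8-one (3S,4S,5R,10R), CNP0161122.1 | C/C=C(/C)C(=O)O[C@H]1CC[C@]2(C)CC(=O)C(C(C)(C)OO)=C[C@H]2[C@]1(C)O | target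

Total step count: 7. Longest linear sequence: 7 steps (1 to 14).

Steps most likely to fail

Step 1, site of the allylic hydroxylation. The ene step may take its hydrogen from the C15 (or C14) methyl group instead of the C3 methylene. In the ten-membered ring the C3–H bonds lie close to the plane of the C4=C5 bond, whereas methyl C–H bonds align freely, so the hydroxyl may end on a methyl carbon, with over-oxidation as a second drain. The fallback sets out from 1 and returns at 10; it oxygenates C3 only after the ring system is rigid. Germacrone 1 is cyclised with anhydrous TsOH in CH2Cl2, the same transannular closure ended by loss of the axial C3 proton, to rac-eudesma-3,7(11)-dien-8-one F1. OsO4 (cat.) with N-methylmorpholine N-oxide should add to the electron-rich C3=C4 bond from the α face, opposite the axial C10 methyl, to give rac-3α,4α-dihydroxyeudesm-7(11)-en-8-one F2. Parikh–Doering oxidation (SO3·pyridine, DMSO, Et3N) of the secondary hydroxyl gives rac-4α-hydroxyeudesm-7(11)-ene-3,8-dione F3. NaBH4 (MeOH/CH2Cl2, −78 °C) should reduce the saturated C3 ketone ahead of the hindered conjugated C8 ketone by axial hydride delivery, giving rac-3β,4α-dihydroxyeudesm-7(11)-en-8-one F4. Lipase-catalysed acetylation with vinyl acetate then removes the (3R)-enantiomer and leaves diol 10, from which steps 6 and 7 follow.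

Step 4, fate of the C4 cation and sense of folding. Cation 8 may lose a proton (toward C3 to a silyl enol ether, toward C15 or C5) or suffer a 1,2-hydride shift from C3 before water arrives. The carbinol may also re-ionise under the acid, and part of the material may fold with the silyloxy group pseudo-axial and give the C4/C5/C10 diastereomer. The fallback sets out from 7 and returns at 9; the closure is triggered by a bromonium ion instead of a proton, so no Brønsted acid is present and the hydration is not reversed. NBS in acetone/H2O at 0 °C should attack C1=C10 at C1, with C5 closing on C10 and water taken up at C4, a known cyclization mode of germacra-1(10),4-dienes. This gives 1β-bromo-3β-(tert-butyldiphenylsilyloxy)-4α-hydroxyeudesm-7(11)-en-8-one F5, at which stage any diastereomer from the minor fold would be separated. Bu3SnH with AIBN (toluene, 80 °C) then replaces the equatorial C1 bromine by hydrogen and returns 9.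

Step 7, chemoselectivity of the photo-oxygenation. The electron-poor enone needs long irradiation. During it the angelate C=C (itself an ene-active α,β-unsaturated ester) and the C12/C13 methyl hydrogens may compete, while the product hydroperoxide stays exposed to light and sensitiser. The fallback sets out from 9 and returns at 14; the oxygenation is moved ahead of the angelate. Silyl ether 9 is photo-oxygenated under the conditions of step 7 to 3β-(tert-butyldiphenylsilyloxy)-4α-hydroxy-11-hydroperoxyeudesm-6-en-8-one F6. The OOH group is masked with 2-methoxypropene and pyridinium p-toluenesulfonate as the 2-methoxyprop-2-yl peroxyketal F7. TBAF/AcOH removes the silyl group to give 3β,4α-dihydroxy-11-(2-methoxyprop-2-ylperoxy)eudesm-6-en-8-one F8. Angeloylation as in step 6 gives 3β-angeloyloxy-4α-hydroxy-11-(2-methoxyprop-2-ylperoxy)eudesm-6-en-8-one F9. AcOH/THF/H2O at rt then releases hydroperoxide 14.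

Further compounds
F1 | step 1 | rac-eudesma-3,7(11)-dien-8-one (5α-H, 10β-methyl; relative configuration) | C1C[C@]2(C)CC(=O)C(=C(C)C)C[C@H]2C(C)=C1
F2 | step 1 | rac-3α,4α-dihydroxyeudesm-7(11)-en-8-one (relative configuration) | O[C@@H]1CC[C@]2(C)CC(=O)C(=C(C)C)C[C@H]2[C@]1(C)O
F3 | step 1 | rac-4α-hydroxyeudesm-7(11)-ene-3,8-dione (relative configuration) | O=C1CC[C@]2(C)CC(=O)C(=C(C)C)C[C@H]2[C@]1(C)O
F4 | step 1 | rac-3β,4α-dihydroxyeudesm-7(11)-en-8-one (racemate of 10; relative configuration) | O[C@H]1CC[C@]2(C)CC(=O)C(=C(C)C)C[C@H]2[C@]1(C)O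
F5 | step 4 | 1β-bromo-3β-(tert-butyldiphenylsilyloxy)-4α-hydroxyeudesm-7(11)-en-8-one | CC(C)(C)[Si](c1ccccc1)(c1ccccc1)O[C@H]1C[C@@H](Br)[C@]2(C)CC(=O)C(=C(C)C)C[C@H]2[C@]1(C)O
F6 | step 7 | 3β-(tert-butyldiphenylsilyloxy)-4α-hydroxy-11-hydroperoxyeudesm-6-en-8-one | CC(C)(C)[Si](c1ccccc1)(c1ccccc1)O[C@H]1CC[C@]2(C)CC(=O)C(C(C)(C)OO)=C[C@H]2[C@]1(C)O
F7 | step 7 | 3β-(tert-butyldiphenylsilyloxy)-4α-hydroxy-11-(2-methoxyprop-2-ylperoxy)eudesm-6-en-8-one | CC(C)(C)[Si](c1ccccc1)(c1ccccc1)O[C@H]1CC[C@]2(C)CC(=O)C(C(C)(C)OOC(C)(C)OC)=C[C@H]2[C@]1(C)O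
F8 | step 7 | 3β,4α-dihydroxy-11-(2-methoxyprop-2-ylperoxy)eudesm-6-en-8-one | O[C@H]1CC[C@]2(C)CC(=O)C(C(C)(C)OOC(C)(C)OC)=C[C@H]2[C@]1(C)O
F9 | step 7 | 3β-angeloyloxy-4α-hydroxy-11-(2-methoxyprop-2-ylperoxy)eudesm-6-en-8-one | C/C=C(/C)C(=O)O[C@H]1CC[C@]2(C)CC(=O)C(C(C)(C)OOC(C)(C)OC)=C[C@H]2[C@]1(C)O
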